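**Retrosynthetic overview**
1. The C8 ester is made last: the macrocyclic C8 alcohol is acylated with a silyl-protected 2-(hydroxymethyl)acrylic acid, then desilylated.
2. Key disconnection is the lactone C6–O bond: Pd(II) oxypalladation of an (Ra)-2,3-allenoic acid closes the butenolide and sets C6, and the resulting C7–Pd bond adds to the tethered C8 aldehyde to close the ten-membered ring.
3. The allenoic acid comes from an epoxy propargylic mesylate and CO (anti-SN2′); the oxirane comes from hydroxyl-directed threo epoxidation of a (Z)-allylic, propargylic carbinol.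
4. The chain comes from Pd homoenolate coupling of a cyclopropanol (Kulinkovich product of (R)-α-methyl-γ-butyrolactone) with a (Z)-alkenyl iodide made by asymmetric alkynylation of (Z)-3-iodobut-2-enal with propargyl acetate.
5. Ring order: oxirane, then butenolide, then cyclodecane (the last two in one operation).

Assumption: the SMILES is read literally, i.e. (4R,5S,6S,8S,10R) with C3 and C6 cis on the oxirane; C1–C15 in the comments are germacrane locants of the target; except in step 10, ligand enantiomers are named as expected from the closest precedent and would be exchanged for the antipode if the observed sense were opposite.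

Step 1
Reactants: 1 but-2-yn-1-ol
Product: 3 (Z)-3-iodobut-2-en-1-ol, via cyclic alkenylalanate 2 (not isolated)
Conditions: Red-Al, THF, 0 °C to rt; then I2, −78 °C
Reagents that add atoms: iodine, II; Red-Al, [Na+].COCCO[AlH2-]OCCOC (its Na, Al and alkoxy groups are found only in 2)
Why: Alkoxide-directed trans-hydroalumination places Al on C3 in a five-membered alanate and iodinolysis goes with retention, so iodine ends cis to CH2OH (hydroalumination–iodination of a propargylic alcohol).

Step 2
Reactants: 3 (Z)-3-iodobut-2-en-1-ol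
Product: 4 (Z)-3-iodobut-2-enal
Conditions: MnO2, CH2Cl2, rt, dark
Reagents that add atoms: none
Why: MnO2 oxidises only the allylic alcohol and leaves the vinyl iodide and the Z geometry untouched (allylic oxidation).

Step 3
Reactants: 4 (Z)-3-iodobut-2-enal; 5 prop-2-yn-1-yl acetate
Product: 7 (4S,5Z)-4-hydroxy-6-iodohept-5-en-2-yn-1-yl acetate, via alkynylmethylzinc 6 (not isolated)
Conditions: Me2Zn, (R,R)-ProPhenol (10 mol%), Ph3PO (20 mol%), toluene, 4 °C
Reagents that add atoms: dimethylzinc, C[Zn]C (its Zn and CH3 are found only in 6, not in 7)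
Why: Trost ProPhenol dinuclear-zinc alkynylation of an enal delivers the alkynyl group to the Re face of the aldehyde and sets the 4S carbinol (future C6, inverted later); acetate and vinyl iodide are inert to alkynylzinc.

Step 4
Reactants: 8 3-methylidenedihydrofuran-2(3H)-one
Product: 9 (R)-3-methyldihydrofuran-2(3H)-one
Conditions: H2 (50 atm), Ru(OAc)2[(S)-BINAP] (0.5 mol%), CH2Cl2/MeOH, 50 °C
Reagents that add atoms: none
Why: Noyori Ru–BINAP asymmetric hydrogenation of the exocyclic olefin sets the 3R methyl centre (future C10).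

Step 5
Reactants: 9 (R)-3-methyldihydrofuran-2(3H)-one
Product: 10 (R)-1-(4-hydroxybutan-2-yl)cyclopropan-1-ol
Conditions: EtMgBr (3.5 equiv), Ti(OiPr)4 (0.5 equiv), THF, 0 °C to rt
Reagents that add atoms: ethylmagnesium bromide, CC[Mg]Br
Why: Kulinkovich reaction: the titanacyclopropane adds twice to the lactone carbonyl to give the cyclopropanol (C1 with C2 and C3) and frees the ring oxygen as the C8 alcohol; the α-centre is not enolised and stays R.

Step 6
Reactants: 10 (R)-1-(4-hydroxybutan-2-yl)cyclopropan-1-ol; 7 (4S,5Z)-4-hydroxy-6-iodohept-5-en-2-yn-1-yl acetate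
Product: 11 (4S,5Z,10R)-4,12-dihydroxy-6,10-dimethyl-9-oxododec-5-en-2-yn-1-yl acetate
Conditions: Pd(OAc)2 (5 mol%), XPhos (10 mol%), K3PO4, toluene, 50 °C
Reagents that add atoms: none
Why: Pd-catalysed cyclopropanol ring-opening cross-coupling (β-carbon elimination to a Pd homoenolate, then reductive elimination with the alkenyl group) forms C3–C4 and unveils the C1 ketone; the alkenyl geometry (C3 cis to C6) is retained and no stereocentre is touched.

Step 7
Reactants: 11 (4S,5Z,10R)-4,12-dihydroxy-6,10-dimethyl-9-oxododec-5-en-2-yn-1-yl acetate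
Product: 12 (4R,5S,6R,10R)-5,6-epoxy-4,12-dihydroxy-6,10-dimethyl-9-oxododec-2-yn-1-yl acetate
Conditions: mCPBA, CH2Cl2/aq. NaHCO3, 0 °C
Reagents that add atoms: mCPBA, OOC(=O)c1cccc(Cl)c1
Why: Hydroxyl-directed (Henbest) epoxidation of a (Z)-allylic alcohol: A1,3 strain holds the carbinol H in the olefin plane, so oxygen is delivered syn to the OH (threo) and the C6 carbinol sets C4 (R) and C5 (S); alkyne and ketone do not react at 0 °C.

Step 8
Reactants: 12 (4R,5S,6R,10R)-5,6-epoxy-4,12-dihydroxy-6,10-dimethyl-9-oxododec-2-yn-1-yl acetate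
Product: 13 (4R,5S,6R,10R)-5,6-epoxy-4-hydroxy-6,10-dimethyl-9,12-dioxododec-2-yn-1-yl acetate
Conditions: TEMPO (10 mol%), PhI(OAc)2 (1.1 equiv), CH2Cl2, rt
Reagents that add atoms: none
Why: Oxoammonium (TEMPO) oxidation takes the primary alcohol much faster than the hindered secondary propargylic one and is neutral toward epoxide and acetate.

Step 9
Reactants: 13 (4R,5S,6R,10R)-5,6-epoxy-4-hydroxy-6,10-dimethyl-9,12-dioxododec-2-yn-1-yl acetate
Product: 15 (Ra)-2-(acetoxymethyl)-4-{(2S,3R)-3-methyl-3-[(4R)-4-methyl-3,6-dioxohexyl]oxiran-2-yl}buta-2,3-dienoic acid, via propargylic mesylate 14 (not isolated)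
Conditions: MsCl, Et3N, CH2Cl2, −40 °C; then Pd(PPh3)4 (5 mol%), CO (1 atm), THF/H2O, −20 to 0 °C
Reagents that add atoms: carbon monoxide, [C-]#[O+]; water, O; methanesulfonyl chloride, CS(=O)(=O)Cl (its CH3SO2 group is found only in 14)
Why: Tsuji–Marshall carbonylation: Pd(0) displaces the mesylate anti-SN2′ at C11, CO inserts with retention and water cleaves the acyl-Pd, so the carbinol centre is transferred to the Ra allene axis and C12 is installed; the low temperature is meant to keep Pd(0) off the oxirane and the primary acetate.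

Step 10
Reactants: 15 (Ra)-2-(acetoxymethyl)-4-{(2S,3R)-3-methyl-3-[(4R)-4-methyl-3,6-dioxohexyl]oxiran-2-yl}buta-2,3-dienoic acid
Product: 16 (4R,5S,6S,8S,10R)-13-acetoxy-4,5-epoxy-8-hydroxy-1-oxogermacr-7(11)-en-12,6-olide
Conditions: [Pd(MeCN)4](BF4)2 (10 mol%), t-BuPyOx (12 mol%, whichever enantiomer leads to the 8S alcohol), 2,6-di-tert-butylpyridine (20 mol%), 4 Å MS, 1,2-dichloroethane, slow addition to 0.002 M, 40 °C
Reagents that add atoms: none
Why: Proposed new method: Pd(II)-catalysed oxypalladation/carbonyl-insertion macrocyclisation. The carboxylic acid adds anti across the Pd(II)-bound C6=C7 bond of the allenoic acid (5-endo), forming the lactone C6–O bond with axis-to-centre transfer (Ra gives 6S, net inversion relative to 14); the butenolide C7–Pd(II) bond, which has no β-hydrogen, then inserts the tethered C8 aldehyde and closes the ten-membered ring, the PyOx ligand selecting the aldehyde face that gives 8S, and the proton released in the first step cleaves the Pd alkoxide to turn the catalyst over. Closest known reactions are Ma's Pd(II) coupling–cyclisations of 2,3-allenoic acids with allyl halides or enones and Lu's cationic Pd(II) alkenylpalladium additions to aldehydes.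

Step 11
Reactants: 17 ethyl 2-(hydroxymethyl)acrylate
Product: 18 ethyl 2-({[tert-butyl(dimethyl)silyl]oxy}methyl)acrylate
Conditions: TBSCl, imidazole, CH2Cl2, 0 °C to rt
Reagents that add atoms: TBSCl, CC(C)(C)[Si](C)(C)Cl
Why: Standard silylation of a primary alcohol (silyl ether protection).

Step 12
Reactants: 18 ethyl 2-({[tert-butyl(dimethyl)silyl]oxy}methyl)acrylate
Product: 19 2-({[tert-butyl(dimethyl)silyl]oxy}methyl)acrylic acid
Conditions: LiOH, THF/H2O, 0 °C; 1 M HCl to pH 3 on work-up
Reagents that add atoms: lithium hydroxide, [Li+].[OH-]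
Why: Saponification of the ethyl ester; the TBS ether survives cold LiOH.

Step 13
Reactants: 16 (4R,5S,6S,8S,10R)-13-acetoxy-4,5-epoxy-8-hydroxy-1-oxogermacr-7(11)-en-12,6-olide; 19 2-({[tert-butyl(dimethyl)silyl]oxy}methyl)acrylic acid
Product: 20 (4R,5S,6S,8S,10R)-13-acetoxy-8-[2-({[tert-butyl(dimethyl)silyl]oxy}methyl)acryloyloxy]-4,5-epoxy-1-oxogermacr-7(11)-en-12,6-olide
Conditions: DIC, DMAP (10 mol%), CH2Cl2, 0 °C to rt
Reagents that add atoms: none
Why: Steglich esterification of the only free hydroxyl, with retention at C8; translactonisation to an 8,12-olide would need a bridgehead olefin and is not expected.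

Step 14
Reactants: 20 (4R,5S,6S,8S,10R)-13-acetoxy-8-[2-({[tert-butyl(dimethyl)silyl]oxy}methyl)acryloyloxy]-4,5-epoxy-1-oxogermacr-7(11)-en-12,6-olide
Product: 21 (4R,5S,6S,8S,10R)-13-acetoxy-4,5-epoxy-8-[2-(hydroxymethyl)acryloyloxy]-1-oxogermacr-7(11)-en-12,6-olide (CNP0258719.1)
Conditions: HF·pyridine, THF/pyridine, 0 °C
Reagents that add atoms: none
Why: Fluoride desilylation under buffered conditions; epoxide, acetate, butenolide and the α-methyl ketone are left alone.

**Compound list**
1 | but-2-yn-1-ol | CC#CCO | starting material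
2 | sodium 2,2-bis(2-methoxyethoxy)-3-methyl-2,5-dihydro-1,2-oxaaluminol-2-uide (cyclic alkenylalanate) | CC1=CCO[Al-]1(OCCOC)OCCOC.[Na+] | intermediate (not isolated)
3 | (Z)-3-iodobut-2-en-1-ol | I/C(C)=C\CO | intermediate
4 | (Z)-3-iodobut-2-enal | I/C(C)=C\C=O | intermediate
5 | prop-2-yn-1-yl acetate | C#CCOC(C)=O | starting material
6 | (3-acetoxyprop-1-yn-1-yl)(methyl)zinc | C[Zn]C#CCOC(C)=O | intermediate (not isolated)
7 | (4S,5Z)-4-hydroxy-6-iodohept-5-en-2-yn-1-yl acetate | I/C(C)=C\[C@H](O)C#CCOC(C)=O | intermediate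
8 | 3-methylidenedihydrofuran-2(3H)-one (α-methylene-γ-butyrolactone) | C=C1CCOC1=O | starting material
9 | (R)-3-methyldihydrofuran-2(3H)-one | C1C[C@@H](C)C(=O)O1 | intermediate
10 | (R)-1-(4-hydroxybutan-2-yl)cyclopropan-1-ol | OCC[C@@H](C)C1(O)CC1 | intermediate
11 | (4S,5Z,10R)-4,12-dihydroxy-6,10-dimethyl-9-oxododec-5-en-2-yn-1-yl acetate | OCC[C@@H](C)C(=O)CC/C(C)=C\[C@H](O)C#CCOC(C)=O | intermediate
12 | (4R,5S,6R,10R)-5,6-epoxy-4,12-dihydroxy-6,10-dimethyl-9-oxododec-2-yn-1-yl acetate | OCC[C@@H](C)C(=O)CC[C@@]1(C)O[C@H]1[C@H](O)C#CCOC(C)=O | intermediate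
13 | (4R,5S,6R,10R)-5,6-epoxy-4-hydroxy-6,10-dimethyl-9,12-dioxododec-2-yn-1-yl acetate | O=CC[C@@H](C)C(=O)CC[C@@]1(C)O[C@H]1[C@H](O)C#CCOC(C)=O | intermediate
14 | (4R,5S,6R,10R)-5,6-epoxy-6,10-dimethyl-4-(methylsulfonyloxy)-9,12-dioxododec-2-yn-1-yl acetate | O=CC[C@@H](C)C(=O)CC[C@@]1(C)O[C@H]1[C@H](OS(C)(=O)=O)C#CCOC(C)=O | intermediate (not isolated)
15 | (Ra)-2-(acetoxymethyl)-4-{(2S,3R)-3-methyl-3-[(4R)-4-methyl-3,6-dioxohexyl]oxiran-2-yl}buta-2,3-dienoic acid | O=CC[C@@H](C)C(=O)CC[C@@]1(C)O[C@H]1C=[C@]=C(COC(C)=O)C(=O)O | intermediate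
16 | (4R,5S,6S,8S,10R)-13-acetoxy-4,5-epoxy-8-hydroxy-1-oxogermacr-7(11)-en-12,6-olide | O[C@H]1C[C@@H](C)C(=O)CC[C@@]2(C)O[C@H]2[C@H]2OC(=O)C(COC(C)=O)=C12 | intermediate
17 | ethyl 2-(hydroxymethyl)acrylate | C=C(CO)C(=O)OCC | starting material
18 | ethyl 2-({[tert-butyl(dimethyl)silyl]oxy}methyl)acrylate | C=C(CO[Si](C)(C)C(C)(C)C)C(=O)OCC | intermediate
19 | 2-({[tert-butyl(dimethyl)silyl]oxy}methyl)acrylic acid | C=C(CO[Si](C)(C)C(C)(C)C)C(=O)O | intermediate
20 | (4R,5S,6S,8S,10R)-13-acetoxy-8-[2-({[tert-butyl(dimethyl)silyl]oxy}methyl)acryloyloxy]-4,5-epoxy-1-oxogermacr-7(11)-en-12,6-olide | C=C(CO[Si](C)(C)C(C)(C)C)C(=O)O[C@H]1C[C@@H](C)C(=O)CC[C@@]2(C)O[C@H]2[C@H]2OC(=O)C(COC(C)=O)=C12 | intermediate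
21 | (4R,5S,6S,8S,10R)-13-acetoxy-4,5-epoxy-8-[2-(hydroxymethyl)acryloyloxy]-1-oxogermacr-7(11)-en-12,6-olide | C=C(CO)C(=O)O[C@H]1C[C@@H](C)C(=O)CC[C@@]2(C)O[C@H]2[C@H]2OC(=O)C(COC(C)=O)=C12 | target

**Step count**
Total steps: 14. Longest linear sequence: 10 (steps 1, 2, 3, 6, 7, 8, 9, 10, 13, 14).

**Steps most likely to fail**

Step 10 (the new reaction). The alkenyl-Pd may be protonated to the simple β-H butenolide before the ring closes, or control at C8 may be poor. The fallback uses known chemistry, sets out from 15 and returns at 16. Ma-type iodolactonisation of 15 with N-iodosuccinimide in MeCN makes the same C6–O bond with the same anti course and gives the 4-iodobutenolide aldehyde F1. An intramolecular Nozaki–Hiyama–Kishi reaction of F1 (CrCl2, cat. NiCl2, Kishi's chiral sulfonamide ligand, MeCN/THF, high dilution) then forms C7–C8 and gives 16.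

Step 6. β-Hydride elimination of the Pd homoenolate to an enone, or Pd(0) attack on the propargylic acetate, may win. The fallback sets out from 9 and 7 and returns at 11. Lactone 9 is opened with MeNH(OMe)·HCl/i-PrMgCl to the Weinreb amide F2, and vinylmagnesium bromide converts it into the vinyl ketone F3. Iodide 7 is turned by Miyaura borylation (B2pin2, PdCl2(dppf), KOAc) into the alkenyl pinacol boronate F4. Rh-catalysed Hayashi–Miyaura conjugate addition of F4 to F3 ([Rh(cod)OH]2, dioxane/H2O) gives 11.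

Step 3. The ee or yield may be low with propargyl acetate, or the iodo-enal may isomerise. The fallback sets out from 4 and 5 and returns at 7. Ligand-free Zn(OTf)2/Et3N alkynylation gives the racemic alcohol F5, MnO2 oxidises it to the ynone F6, and Midland reduction with (S)-Alpine-borane (alkynyl as the small group) returns 7.

Further compounds
F1 | step 10 | [(5R)-4-iodo-5-{(2S,3R)-3-methyl-3-[(4R)-4-methyl-3,6-dioxohexyl]oxiran-2-yl}-2-oxo-2,5-dihydrofuran-3-yl]methyl acetate | O=CC[C@@H](C)C(=O)CC[C@@]1(C)O[C@H]1[C@H]2OC(=O)C(COC(C)=O)=C2I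
F2 | step 6 | (R)-4-hydroxy-N-methoxy-N,2-dimethylbutanamide | OCC[C@@H](C)C(=O)N(C)OC
F3 | step 6 | (R)-6-hydroxy-4-methylhex-1-en-3-one | OCC[C@@H](C)C(=O)C=C
F4 | step 6 | (4S,5E)-4-hydroxy-6-(4,4,5,5-tetramethyl-1,3,2-dioxaborolan-2-yl)hept-5-en-2-yn-1-yl acetate (boron cis to C4) | CC1(C)OB(OC1(C)C)/C(C)=C\[C@H](O)C#CCOC(C)=O
F5 | step 3 | (5Z)-4-hydroxy-6-iodohept-5-en-2-yn-1-yl acetate (racemic) | I/C(C)=C\C(O)C#CCOC(C)=O
F6 | step 3 | (5Z)-6-iodo-4-oxohept-5-en-2-yn-1-yl acetate | I/C(C)=C\C(=O)C#CCOC(C)=O
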